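Start with the easy step: the loading on the starting material gives a catalyst charge of 2.00 µM, more than the 1.9 µM of added ligand.

starting material 20 mM; enzyme 0.01 mol%; added ligand 1.9 µM

    enzyme + added ligand ⇌ idle complex, settled at all times (K1 = 7.2 × 10⁶ M⁻¹)
    starting material + enzyme → target + enzyme, rate k2*[starting material]*[enzyme]/(1 + ([starting material]/Km2) + ([starting material]/Ksi2)^2) (Km2 = 9.63 mM, Ksi2 = 4.71 mM, k2 = 60800 M⁻¹ s⁻¹)
    enzyme + enzyme ⇌ resting dimer (K3 = 9.68 × 10⁶ M⁻¹, k3 = 4390 M⁻¹ s⁻¹)

* the form that holds most of the catalyst when 10% of the starting material are converted (resting dimer / enzyme / idle complex)
* its share of the catalyst then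
* factor on the rate of making target when 10% of the starting material are converted if enzyme is charged twice over
* factor on the rate when 10% of the starting material are converted if enzyme is charged at 0.05 mol% instead

- where a step has two of a species, its rate is k times that concentration squared, and two are used at each turn
- a form made of two catalysts counts as two
- charge of starting material (flask): 20 mM

1. Take the quick way first. Hold c(added ligand) at its charge, and the ratio of idle complex to enzyme is 14, which puts 93.2% of the catalyst in the idle complex.

2. Test it by subtraction. That much idle complex leaves you 0.0362 µM of free ligand, far less than the charge you assumed. The quick way cheats.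

3. Now take the second way and balance both charges. Let x be c(enzyme). Then c(idle complex) is the catalyst charge less x, and c(added ligand) is the ligand charge less c(idle complex). Set c(idle complex) equal to 7.2 × 10⁶ M⁻¹ times x times c(added ligand), and solve: x is 0.508 µM.

4. That makes the loose share 25.4%: the part of the catalyst that the ligand balance leaves outside the idle complex, dimer set aside. Your pick for the resting state is the idle complex, at 74.6%.

5. At one conversion, c(starting material) is the same in each flask, so the rate law makes the rate go with c(enzyme). Twice the charge gives a factor of 4.36. A loading of 0.05 mol% means 10.0 µM of catalyst, x of 8.13 µM, a loose share of 81.3% and a factor of 16.0. Your reckoning carries no dimer, and it stops here.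

6. The forecast names the idle complex at 71.7%, with factors of 3.9 and 14.2. It says “the slow dimer has taken just about 7 % of the catalyst and is far from its equilibrium”. Its share is lower than yours, and so are its factors.

7. In the flask, at 1.19 min, the idle complex holds 71.8%, enzyme 21.5% and resting dimer 6.71%, with factors of 3.91 and 14.1; that moment comes sooner than the dimer step's relaxation half-life of 2.21 min, taken at 8.00 min, and the catalyst outside the idle complex, 28.2%, stands above the loose share of 25.4%. In the flask charged at 0.05 mol%, at the same conversion, the loose share of 81.3%, reckoned with dimer set aside, stands beside 81.4% outside the idle complex, and of that catalyst enzyme holds 60.8% and resting dimer 20.6%.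

The constants used here stand for no real mixture.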